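**Retrosynthetic overview**
- The target comes from its 11,15-bis-TBS methyl ester by desilylation and then enzymatic ester hydrolysis (TBS = tert-butyldimethylsilyl).
- That ketone comes from conjugate reduction of a C7=C8 exocyclic enone, itself made by dehydrating a C7 aldol.
- Key bond C7–C8: intermolecular aldol between methyl 7-oxoheptanoate and a regiodefined cyclopentanone enolate. The enolate is generated in the same flask by conjugate addition of the saturated ω-chain organocopper to (R)-4-silyloxycyclopentenone (C12 set trans to C11, then C8 trans to C12).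
- Building blocks: the ω-chain iodide from methyl 3-oxooctanoate (asymmetric hydrogenation sets C15), the enone from an enzymatically desymmetrised cyclopentene monoacetate (carries C11), the aldehyde from cycloheptene.
- Rings: the only ring is never constructed; it is carried in from the cyclopentene starting material and substituted first at C12, then at C8.

Assumption: (1S,4R)-4-hydroxycyclopent-2-en-1-yl acetate (the lipase-derived monoacetate), methyl 3-oxooctanoate and cycloheptene are taken as cheap commercial materials; C7 of compounds 16 and 17 is an epimer mixture and is drawn without configuration.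

**Route**

Step 1
Reactants: 1 methyl 3-oxooctanoate
Product: 2 methyl (S)-3-hydroxyoctanoate
Conditions: H2 (50 atm), RuCl2[(S)-BINAP] (0.1 mol%), MeOH, 50 °C
Reagents that add atoms: none
Why: Noyori asymmetric hydrogenation of a β-keto ester; the (S)-BINAP ruthenium catalyst chelates the keto ester and delivers hydrogen to one carbonyl face, giving the (S)-alcohol (future C15) in high ee.

Step 2
Reactants: 2 methyl (S)-3-hydroxyoctanoate
Product: 3 methyl (S)-3-(tert-butyldimethylsilyloxy)octanoate
Conditions: TBSCl, imidazole, DMF, rt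
Reagents that add atoms: tert-butyldimethylsilyl chloride (TBSCl), C[Si](C)(Cl)C(C)(C)C
Why: Standard imidazole-promoted silylation of a secondary alcohol; the stereocentre is not involved.

Step 3
Reactants: 3 methyl (S)-3-(tert-butyldimethylsilyloxy)octanoate
Product: 4 (S)-3-(tert-butyldimethylsilyloxy)octan-1-ol
Conditions: i-Bu2AlH (2.2 equiv), CH2Cl2, −78 → 0 °C; aq potassium sodium tartrate (KNaC4H4O6)
Reagents that add atoms: none
Why: Hydride reduction of the ester to the primary alcohol; the silyl ether and C3 are untouched.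

Step 4
Reactants: 4 (S)-3-(tert-butyldimethylsilyloxy)octan-1-ol
Product: 5 (S)-tert-butyl[(1-iodooctan-3-yl)oxy]dimethylsilane
Conditions: I2, PPh3, imidazole, CH2Cl2, 0 °C → rt
Reagents that add atoms: iodine, II
Why: Appel-type (Garegg–Samuelsson) iodination by SN2 displacement of the primary alkoxyphosphonium; the secondary silyl ether and its stereocentre are spectators.

Step 5
Reactants: 6 (1S,4R)-4-hydroxycyclopent-2-en-1-yl acetate
Product: 7 (1S,4R)-4-(tert-butyldimethylsilyloxy)cyclopent-2-en-1-yl acetate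
Conditions: TBSCl, imidazole, DMF, 0 °C → rt
Reagents that add atoms: tert-butyldimethylsilyl chloride (TBSCl), C[Si](C)(Cl)C(C)(C)C
Why: Silylation of the free (R)-configured carbinol, which becomes C11 of the target.

Step 6
Reactants: 7 (1S,4R)-4-(tert-butyldimethylsilyloxy)cyclopent-2-en-1-yl acetate
Product: 8 (1S,4R)-4-(tert-butyldimethylsilyloxy)cyclopent-2-en-1-ol
Conditions: K2CO3 (0.2 equiv), MeOH, 0 °C
Reagents that add atoms: none
Why: Base-catalysed transesterification (methanolysis) removes the acetate without touching the TBS ether or either stereocentre.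

Step 7
Reactants: 8 (1S,4R)-4-(tert-butyldimethylsilyloxy)cyclopent-2-en-1-ol
Product: 9 (R)-4-(tert-butyldimethylsilyloxy)cyclopent-2-en-1-one
Conditions: MnO2 (15 equiv), CH2Cl2, rt
Reagents that add atoms: none
Why: Neutral allylic alcohol oxidation; no base is present, so the β-silyloxy enone does not eliminate and C4 keeps its configuration.

Step 8
Reactants: 10 cycloheptene
Product: 12 methyl 7-oxoheptanoate, via 7-hydroperoxy-7-methoxyheptanal 11 (not isolated)
Conditions: O3, CH2Cl2/MeOH (5:1), NaHCO3, −78 °C; then Ac2O, Et3N, 0 °C → rt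
Reagents that add atoms: ozone, [O-][O+]=O; methanol, CO
Why: Schreiber unsymmetrical ozonolysis; methanol traps the Criegee carbonyl oxide as a methoxy hydroperoxide, which Ac2O/Et3N dehydrates to the methyl ester while the other terminus stays an aldehyde.

Step 9 (key step)
Reactants: 5 (S)-tert-butyl[(1-iodooctan-3-yl)oxy]dimethylsilane; 9 (R)-4-(tert-butyldimethylsilyloxy)cyclopent-2-en-1-one; 12 methyl 7-oxoheptanoate
Product: 16 methyl 7-[(1S,2R,3R)-3-(tert-butyldimethylsilyloxy)-2-[(3S)-3-(tert-butyldimethylsilyloxy)octyl]-5-oxocyclopentyl]-7-hydroxyheptanoate (C7 epimer mixture), via alkyllithium 13 (not isolated), via alkylcopper 14 (not isolated), via copper enolate 15 (not isolated)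
Conditions: 5 (1.2 equiv), t-BuLi (2.0 equiv per iodide), Et2O/pentane, −78 °C; CuI, Bu3P (2.6 equiv), THF, −78 °C; 9, −78 → −40 °C; 12 (1.3 equiv), −78 °C; aq NH4Cl
Reagents that add atoms: none
Why: Iodine–lithium exchange and transmetallation give a phosphine-ligated alkylcopper that adds 1,4 to enone 9 anti to the silyloxy group (sets C12 trans to C11), and the regiodefined enolate 15 is then trapped by aldehyde 12 in an intermolecular aldol addition anti to the new C12 chain (forms C7–C8, sets C8 trans to C12; C7 is a disposable epimer mixture), a tandem conjugate addition–aldol three-component coupling.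

Step 10
Reactants: 16 aldol adduct (C7 epimer mixture)
Product: 18 methyl (E)-7-[(2R,3R)-3-(tert-butyldimethylsilyloxy)-2-[(3S)-3-(tert-butyldimethylsilyloxy)octyl]-5-oxocyclopentylidene]heptanoate (minor Z isomer carried along), via C7 mesylate 17 (not isolated)
Conditions: MsCl (3 equiv), DMAP (10 equiv), CH2Cl2, 0 °C → rt
Reagents that add atoms: none
Why: Mesylation of the aldol hydroxyl followed by DMAP-promoted E1cB elimination through the acidic C8–H gives the conjugated exocyclic enone; both C7 epimers converge, and C11, C12 and C15 are untouched.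

Step 11
Reactants: 18 exocyclic enone
Product: 20 methyl 7-[(1R,2R,3R)-3-(tert-butyldimethylsilyloxy)-2-[(3S)-3-(tert-butyldimethylsilyloxy)octyl]-5-oxocyclopentyl]heptanoate, via copper enolate 19 (not isolated)
Conditions: [(Ph3P)CuH]6 (0.4 equiv), H2O (3 equiv), degassed toluene, rt; silica gel chromatography
Reagents that add atoms: none
Why: Copper hydride conjugate (1,4) reduction touches only the enone, and C-protonation of enolate 19 gives the thermodynamically preferred 8,12-trans ketone (the outcome known from cuprate additions to 2-alkyl-4-silyloxycyclopentenones), any 8-epimer equilibrating to it on silica gel or with KOAc in MeOH.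

Step 12
Reactants: 20 bis-TBS methyl ester
Product: 21 methyl 7-[(1R,2R,3R)-3-hydroxy-2-[(3S)-3-hydroxyoctyl]-5-oxocyclopentyl]heptanoate (13,14-dihydro-PGE1 methyl ester)
Conditions: HF·pyridine, MeCN, 0 °C → rt
Reagents that add atoms: none
Why: Fluoride-mediated desilylation under mildly acidic conditions removes both TBS ethers without dehydrating the β-hydroxy ketone or epimerising C8.

Step 13
Reactants: 21 13,14-dihydro-PGE1 methyl ester
Product: 22 13,14-dihydro-PGE1
Conditions: porcine liver esterase, phosphate buffer pH 8/acetone, 25 °C; then citric acid to pH 4, EtOAc extraction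
Reagents that add atoms: water, O
Why: Enzymatic ester hydrolysis at near-neutral pH avoids the β-elimination (PGA formation) and C8 epimerisation that hydroxide would cause.

**Compound list**

1 | methyl 3-oxooctanoate | CCCCCC(=O)CC(=O)OC | starting material
2 | methyl (S)-3-hydroxyoctanoate | CCCCC[C@H](O)CC(=O)OC | intermediate
3 | methyl (S)-3-(tert-butyldimethylsilyloxy)octanoate | CCCCC[C@H](O[Si](C)(C)C(C)(C)C)CC(=O)OC | intermediate
4 | (S)-3-(tert-butyldimethylsilyloxy)octan-1-ol | CCCCC[C@H](O[Si](C)(C)C(C)(C)C)CCO | intermediate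
5 | (S)-tert-butyl[(1-iodooctan-3-yl)oxy]dimethylsilane | CCCCC[C@H](O[Si](C)(C)C(C)(C)C)CCI | intermediate
6 | (1S,4R)-4-hydroxycyclopent-2-en-1-yl acetate (cis; also sold as (1R,4S)-cis-4-acetoxycyclopent-2-en-1-ol) | CC(=O)O[C@@H]1C=C[C@H](O)C1 | starting material
7 | (1S,4R)-4-(tert-butyldimethylsilyloxy)cyclopent-2-en-1-yl acetate (cis) | CC(=O)O[C@@H]1C=C[C@H](O[Si](C)(C)C(C)(C)C)C1 | intermediate
8 | (1S,4R)-4-(tert-butyldimethylsilyloxy)cyclopent-2-en-1-ol (cis) | O[C@@H]1C=C[C@H](O[Si](C)(C)C(C)(C)C)C1 | intermediate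
9 | (R)-4-(tert-butyldimethylsilyloxy)cyclopent-2-en-1-one | O=C1C=C[C@H](O[Si](C)(C)C(C)(C)C)C1 | intermediate
10 | cycloheptene | C1=CCCCCC1 | starting material
11 | 7-hydroperoxy-7-methoxyheptanal | O=CCCCCCC(OC)OO | intermediate (not isolated)
12 | methyl 7-oxoheptanoate | O=CCCCCCC(=O)OC | intermediate
13 | [3-(tert-butyldimethylsilyloxy)octyl]lithium, configuration of 5 retained (formally R because lithium ranks below carbon) | CCCCC[C@H](O[Si](C)(C)C(C)(C)C)CC[Li] | intermediate (not isolated)
14 | [(3S)-3-(tert-butyldimethylsilyloxy)octyl]copper, Bu3P-ligated | CCCCC[C@H](O[Si](C)(C)C(C)(C)C)CC[Cu] | intermediate (not isolated)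
15 | copper (3R,4R)-4-(tert-butyldimethylsilyloxy)-3-[(3S)-3-(tert-butyldimethylsilyloxy)octyl]cyclopent-1-en-1-olate | CCCCC[C@H](O[Si](C)(C)C(C)(C)C)CC[C@H]1[C@H](O[Si](C)(C)C(C)(C)C)CC(O[Cu])=C1 | intermediate (not isolated)
16 | methyl 7-[(1S,2R,3R)-3-(tert-butyldimethylsilyloxy)-2-[(3S)-3-(tert-butyldimethylsilyloxy)octyl]-5-oxocyclopentyl]-7-hydroxyheptanoate (C7 epimers; ring substituents all trans) | CCCCC[C@H](O[Si](C)(C)C(C)(C)C)CC[C@H]1[C@H](O[Si](C)(C)C(C)(C)C)CC(=O)[C@@H]1C(O)CCCCCC(=O)OC | intermediate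
17 | C7 methanesulfonate of 16 (C7 epimers) | CCCCC[C@H](O[Si](C)(C)C(C)(C)C)CC[C@H]1[C@H](O[Si](C)(C)C(C)(C)C)CC(=O)[C@@H]1C(OS(C)(=O)=O)CCCCCC(=O)OC | intermediate (not isolated)
18 | methyl (E)-7-[(2R,3R)-3-(tert-butyldimethylsilyloxy)-2-[(3S)-3-(tert-butyldimethylsilyloxy)octyl]-5-oxocyclopentylidene]heptanoate | CCCCC[C@H](O[Si](C)(C)C(C)(C)C)CC[C@H]1[C@H](O[Si](C)(C)C(C)(C)C)CC(=O)/C1=C/CCCCCC(=O)OC | intermediate
19 | copper (3R,4R)-4-(tert-butyldimethylsilyloxy)-3-[(3S)-3-(tert-butyldimethylsilyloxy)octyl]-2-(7-methoxy-7-oxoheptyl)cyclopent-1-en-1-olate, Ph3P-ligated | CCCCC[C@H](O[Si](C)(C)C(C)(C)C)CC[C@H]1[C@H](O[Si](C)(C)C(C)(C)C)CC(O[Cu])=C1CCCCCCC(=O)OC | intermediate (not isolated)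
20 | methyl 7-[(1R,2R,3R)-3-(tert-butyldimethylsilyloxy)-2-[(3S)-3-(tert-butyldimethylsilyloxy)octyl]-5-oxocyclopentyl]heptanoate | CCCCC[C@H](O[Si](C)(C)C(C)(C)C)CC[C@H]1[C@H](O[Si](C)(C)C(C)(C)C)CC(=O)[C@@H]1CCCCCCC(=O)OC | intermediate
21 | methyl 7-[(1R,2R,3R)-3-hydroxy-2-[(3S)-3-hydroxyoctyl]-5-oxocyclopentyl]heptanoate | CCCCC[C@H](O)CC[C@H]1[C@H](O)CC(=O)[C@@H]1CCCCCCC(=O)OC | intermediate
22 | 13,14-dihydro-PGE1, 7-[(1R,2R,3R)-3-hydroxy-2-[(3S)-3-hydroxyoctyl]-5-oxocyclopentyl]heptanoic acid | CCCCC[C@H](O)CC[C@H]1[C@H](O)CC(=O)[C@@H]1CCCCCCC(=O)O | target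

**Totals**
Total step count: 13.
Longest linear sequence: 9 steps (steps 1–4, then 9–13, from methyl 3-oxooctanoate).

**Three steps most likely to fail, with fallbacks**

Step 9 (tandem conjugate addition–aldol). Risks are incomplete enolate trapping, retro-aldol on warming, or proton transfer from the enolisable aldehyde. The fallback separates the two bond formations. It sets out from 5 and 9: the same copper-mediated conjugate addition is run, but the enolate is quenched with Me3SiCl/Et3N at −78 °C to isolate {[(3R,4R)-4-(tert-butyldimethylsilyloxy)-3-[(3S)-3-(tert-butyldimethylsilyloxy)octyl]cyclopent-1-en-1-yl]oxy}trimethylsilane F1. Aldehyde 12 is then joined to F1 by a Mukaiyama aldol addition (BF3·OEt2, CH2Cl2, −78 °C), again anti to the C12 chain, and the route is rejoined at aldol 16.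

Step 11 (conjugate reduction and C8 configuration). Risks are over-reduction or a substantial amount of the 8-epimer. The fallback avoids the enone altogether and sets out from aldol 16. The C7 hydroxyl is converted into the O-phenyl thionocarbonate of 16 F2 (PhOC(S)Cl, pyridine, DMAP, CH2Cl2, 0 °C) and removed by Barton–McCombie radical deoxygenation (Bu3SnH, AIBN, toluene, 80 °C). C8, already set trans in the aldol step, is never touched, and the route is rejoined at ketone 20.

Step 13 (enzymatic hydrolysis next to a β-hydroxy ketone). Risks are slow hydrolysis or dehydration to the PGA-type enone. The fallback cleaves the ester before the β-hydroxy ketone is unveiled and sets out from 20. Treatment with Me3SnOH (1,2-dichloroethane, 70–80 °C) gives 7-[(1R,2R,3R)-3-(tert-butyldimethylsilyloxy)-2-[(3S)-3-(tert-butyldimethylsilyloxy)octyl]-5-oxocyclopentyl]heptanoic acid F3. Both silyl ethers are then removed with HF·pyridine in MeCN, coming back to the route at the target 22.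

**Further compounds**

F1 | step 9 | {[(3R,4R)-4-(tert-butyldimethylsilyloxy)-3-[(3S)-3-(tert-butyldimethylsilyloxy)octyl]cyclopent-1-en-1-yl]oxy}trimethylsilane | CCCCC[C@H](O[Si](C)(C)C(C)(C)C)CC[C@H]1[C@H](O[Si](C)(C)C(C)(C)C)CC(O[Si](C)(C)C)=C1
F2 | step 11 | methyl 7-[(1S,2R,3R)-3-(tert-butyldimethylsilyloxy)-2-[(3S)-3-(tert-butyldimethylsilyloxy)octyl]-5-oxocyclopentyl]-7-(phenoxycarbonothioyloxy)heptanoate (C7 epimers) | CCCCC[C@H](O[Si](C)(C)C(C)(C)C)CC[C@H]1[C@H](O[Si](C)(C)C(C)(C)C)CC(=O)[C@@H]1C(OC(=S)Oc1ccccc1)CCCCCC(=O)OC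
F3 | step 13 | 7-[(1R,2R,3R)-3-(tert-butyldimethylsilyloxy)-2-[(3S)-3-(tert-butyldimethylsilyloxy)octyl]-5-oxocyclopentyl]heptanoic acid | CCCCC[C@H](O[Si](C)(C)C(C)(C)C)CC[C@H]1[C@H](O[Si](C)(C)C(C)(C)C)CC(=O)[C@@H]1CCCCCCC(=O)O
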